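1. A closed, stirred vessel holds both mirror-image substrates, and the single-handed coupling partner turns each into its product.

| setting | eta | alpha | Wednesday's | Saturday's | Thursday's | Tuesday's | Friday's |
|---|---|---|---|---|---|---|---|
| left-handed substrate | 0.039 M | 0.029 M | 0.058 M | 0.058 M | 0.058 M | 0.058 M | 0.058 M |
| right-handed substrate | 0.039 M | 0.029 M | 0.058 M | 0.058 M | 0.058 M | 0.058 M | 0.058 M |
| coupling partner | 0.0696 M | 0.0696 M | 0.0696 M | 0.0400 M | 0.200 M | 0.100 M | 0.150 M |
| remark | run made earlier | run made earlier |  |  |  |  |  |
| time |  |  | 15 min | 15 min | 15 min | 15 min | 15 min |

| run | time / min | left-handed product / % | right-handed product / % |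
|---|---|---|---|
| eta | 0.417 | 13 | 1 |
| eta | 1.00 | 25 | 1 |
| eta | 2.50 | 38 | 3 |
| eta | 5.00 | 44 | 1 |
| alpha | 0.667 | 17 | 1 |
| alpha | 2.00 | 36 | 0 |
| alpha | 3.00 | 40 | 1 |
| alpha | 5.00 | 49 | 2 |

(standard deviation of a reading: 1.5 percentage points)

* all flasks from highest to lowest excess of left-handed product over right-handed product, at 15 min (Wednesday's / Saturday's / Thursday's / Tuesday's / Friday's)
* the same order at 2.0 h (Wednesday's / Saturday's / Thursday's / Tuesday's / Friday's)
* the excess of left-handed product over right-handed product of the flask you put first, at 15 min
* the excess of left-handed product over right-handed product of the flask you put last, at 15 min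

- coupling partner is single-handed; left-handed substrate and right-handed substrate are mirror images of each other, charged as a racemate, each of them at the stated concentration
- the handed part of coupling partner does not stay in what it makes, so the products of the two hands are mirror images too

2. The alpha run reads 49% left-handed product against 2% right-handed product at 5.00 min. Within a scatter of 1.5 percentage points, these readings show a high selectivity factor: the coupling partner takes the left-handed substrate first, so its balance is reckoned against that charge.

3. Thursday's charges 0.200 M of coupling partner against 0.058 M of left-handed substrate, a difference of 0.142 M. This is the partner surplus: partner charge minus left-handed substrate charge. Wednesday's has 0.0116 M, Tuesday's 0.0420 M and Friday's 0.0920 M. Saturday's has −0.0180 M, so there the partner is the limiting reagent, and Saturday's products cannot pass 34.5% of the substrates charged.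

4. First extreme: the right-handed substrate does not react, and the excess is complete.

5. Second extreme: the left-handed substrate reacts completely and the surplus ends wholly in right-handed product, so the excess is (left-handed charge − surplus)/(left-handed charge + surplus). That gives 66.7% for Wednesday's and 16.0% for Tuesday's. Friday's and Thursday's surpluses exceed the equal right-handed charge, so in this extreme both stand at zero.

6. Each flask with a positive surplus starts near the first extreme and drifts towards the second. My ranking follows rising surplus at both times: Saturday's, Wednesday's, Tuesday's, Friday's, Thursday's.

7. The forecast gives Saturday's > Wednesday's > Tuesday's > Friday's > Thursday's at 15 min and Saturday's > Wednesday's > Tuesday's > Friday's > Thursday's at 2.0 h, with top 94% (90% to 97%) and low 50% (37% to 65%). Its ground: “Excess partner keeps eating the right-handed substrate after the left is gone.”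

8. The flasks give Saturday's > Wednesday's > Tuesday's > Friday's > Thursday's at 15 min and Saturday's > Wednesday's > Tuesday's > Friday's > Thursday's at 2.0 h, with top 95.6% and low 56.3%.

    coupling partner → decomposition product (k = 4.12 × 10⁻⁶ /s)
    coupling partner + left-handed substrate → left-handed product (k = 0.196 /M/s)
    coupling partner + right-handed substrate → right-handed product (k = 0.00270 /M/s)

9. Saturday's excess has come to rest: its coupling partner stands at 1.06% of its charge at 15.0 min, and ten times the time leaves the excess at 95.6%. Thursday's has not: with a surplus of 0.142 M, its right-handed product climbs from 14.0% to 45.8% by 150 min, and its excess falls from 56.3% to 4.42%.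

10. The neighbour flask, Saturday's with 0.068 M of coupling partner, has a surplus of 0.0100 M, so its second extreme is 70.6%. At 15.0 min that neighbour flask stands at 91.2%, with 48.1% left-handed product.

The readings are calculated for an exercise; noise was put on by code.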